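**Plan**
- Cladiellane numbering is used: THF = O, C2, C1, C10, C9; oxonane = O, C2–C9; cyclohexane = C1, C10–C14; lactone through C15–C16. The retrosynthesis cuts, in this order, the C16(=O)–O–C3 lactone bond and the C4 ester, then C3–C4, C8–C9, C2–C3, C1–C2 and C9–C10.
- Enabling feature: C3 (quaternary, bearing CH3 and the lactone oxygen) and C4 (bearing the octanoate) are neighbouring oxygenated carbons inside the nine-membered cyclic ether. This 1,2-diol maps onto a methyl ketone on C2 and an aldehyde at the end of the C9 chain, joined by reductive carbonyl coupling.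
- Forward: (R)-carvone gives the cyclohexane with the C11 carbinol and a C10 enal. Conjugate addition, acyl-anion addition and acetalisation build the cis-fused THF acetal. Oxocarbenium allylation adds C4–C8, the samarium pinacol closes the oxonane, and lactonisation closes the last ring.
- Stereochemistry: C14 from carvone; C11 from its trans epoxide; C1 by anti conjugate addition; C10 by kinetic protonation; C15 by substrate-controlled hydroboration; C2 by equilibration; C9 by convex-face attack; C6 from (R)-α-hydroxy-γ-butyrolactone; C3 and C4 in the pinacol step.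

Key step: step 21

Remark on the chemistry: target configuration in this numbering is 1S,2S,3S,4R,6R,9S,10R,11R,14R,15R. Compounds 8, 20 and 21 are epimer mixtures at one centre that is oxidised (step 6) or equilibrated (step 15) afterwards. Acetals 22–24 are drawn as the exo-methoxy anomer; both anomers give the same oxocarbenium ion in step 18.

**Route**

Step 1
Reactants: 1 (R)-α-hydroxy-γ-butyrolactone
Product: 2 (R)-α-(tert-butyldimethylsilyloxy)-γ-butyrolactone
Conditions: TBSCl, imidazole, DMF, rt
Reagents that add atoms: tert-butyldimethylsilyl chloride, CC(C)(C)[Si](C)(C)Cl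
Why: Imidazole-promoted silylation (Corey TBS protection) of the secondary hydroxyl leaves the stereocentre that becomes C6 untouched.

Step 2
Reactants: 2 (R)-α-(tert-butyldimethylsilyloxy)-γ-butyrolactone
Product: 4 (R)-hydroxy allylsilane, via bis(silylmethyl) carbinol 3 (not isolated)
Conditions: CeCl3 (anhydrous), Me3SiCH2MgCl, THF, −78 °C → rt; then SiO2, CH2Cl2, rt
Reagents that add atoms: (trimethylsilylmethyl)magnesium chloride, C[Si](C)(C)C[Mg]Cl
Why: The organocerium reagent adds twice to the lactone carbonyl without enolising the α-silyloxy centre, and the β-hydroxysilane then loses Me3SiOH on silica in a Peterson elimination (Bunnelle–Narayanan allylsilane synthesis).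

Step 3
Reactants: 4 (R)-hydroxy allylsilane
Product: 5 (R)-bis-TBS allylsilane
Conditions: TBSCl, imidazole, CH2Cl2, 0 °C
Reagents that add atoms: tert-butyldimethylsilyl chloride, CC(C)(C)[Si](C)(C)Cl
Why: Silylation of the only free (primary) hydroxyl by the Corey TBS protocol masks the future C4 oxygen as an ether that can later be removed in the presence of the secondary one.

Step 4
Reactants: 6 (R)-carvone
Product: 7 trans-carvone oxide
Conditions: 30% H2O2, NaOH (cat.), MeOH, 0 °C
Reagents that add atoms: hydrogen peroxide, OO
Why: In this Weitz–Scheffer nucleophilic epoxidation hydroperoxide adds to the enone β-carbon anti to the isopropenyl group, so the oxirane oxygen on the future C11 is trans to the C14 substituent as the C11 carbinol of the target requires.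

Step 5
Reactants: 7 trans-carvone oxide
Product: 8 1,2-diol
Conditions: LiAlH4, THF, 0 °C → reflux
Reagents that add atoms: none
Why: Hydride reduces the ketone and then opens the trisubstituted oxirane by SN2 attack at its secondary carbon (the regiochemistry of LiAlH4 with 1-methylcyclohexene oxides), so the C11–O bond keeps its configuration and the new secondary carbinol, an epimer mixture, is oxidised in the next step.

Step 6
Reactants: 8 1,2-diol
Product: 9 α-hydroxy ketone
Conditions: IBX, DMSO, rt
Reagents that add atoms: none
Why: IBX oxidises the secondary hydroxyl of a secondary/tertiary 1,2-diol to the α-ketol without glycol cleavage and cannot oxidise the tertiary hydroxyl.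

Step 7
Reactants: 9 α-hydroxy ketone
Product: 10 triethylsilyl ether
Conditions: TESOTf, 2,6-lutidine, CH2Cl2, −78 °C
Reagents that add atoms: triethylsilyl trifluoromethanesulfonate, CC[Si](CC)(CC)OS(=O)(=O)C(F)(F)F
Why: A silyl triflate with a hindered pyridine base silylates the tertiary hydroxyl at low temperature (standard TES protection), which avoids alkoxide chemistry in steps 8–10 and blocks retro-aldol cleavage of the later β-oxygenated aldehyde.

Step 8
Reactants: 10 triethylsilyl ether
Product: 11 enol triflate
Conditions: KHMDS, THF, −78 °C; then PhNTf2, −78 → 0 °C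
Reagents that add atoms: N-phenylbis(trifluoromethanesulfonimide), O=S(=O)(N(c1ccccc1)S(=O)(=O)C(F)(F)F)C(F)(F)F
Why: The ketone can be deprotonated only at C1 because C11 is quaternary, so triflation of the potassium enolate (enol triflate formation) gives a single regioisomer.

Step 9
Reactants: 11 enol triflate
Product: 12 enal
Conditions: Pd(PPh3)4 (5 mol %), CO (3 atm), Bu3SnH (slow addition), THF, 50 °C
Reagents that add atoms: carbon monoxide, [C-]#[O+]
Why: Palladium-catalysed reductive carbonylation of a vinyl triflate (Stille formylation) proceeds by oxidative addition, CO insertion and hydride transfer from tin and places the aldehyde carbon C9 on C10.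

Step 10
Reactants: 12 enal
Product: 14 cis-disubstituted aldehyde, via TMS enol ether 13 (not isolated)
Conditions: (2-methylprop-1-enyl)MgBr, CuI·2LiCl (10 mol %), TMSCl, THF, −78 °C; then 1 M HCl, THF, 0 °C
Reagents that add atoms: (2-methylprop-1-enyl)magnesium bromide, CC(C)=C[Mg]Br
Why: Copper-catalysed, TMSCl-assisted 1,4-addition of the alkenyl Grignard reagent puts the alkenyl group on C1 anti to the neighbouring isopropenyl group, and hydrolysis of the silyl enol ether protonates C10 on the face opposite the C1 substituent, which allylic 1,3-strain holds axial, giving the cis C1/C10 relationship of the later cis-fused furan.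

Step 11
Reactants: 14 cis-disubstituted aldehyde
Product: 15 dimethyl acetal
Conditions: HC(OMe)3, CSA (0.1 equiv), MeOH, rt
Reagents that add atoms: trimethyl orthoformate, COC(OC)OC; methanol, CO
Why: Acid-catalysed acetalisation with orthoformate as water scavenger masks the aldehyde for the hydroboration and ozonolysis steps, and the same acidic methanol solvolyses the tertiary triethylsilyl ether, which is not needed once C9 is an acetal.

Step 12
Reactants: 15 dimethyl acetal
Product: 17 primary alcohol, via B-alkyl-9-BBN borane 16 (not isolated)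
Conditions: 9-BBN, THF, 0 °C → rt; then 3 M NaOH, 30% H2O2, 0 °C
Reagents that add atoms: hydrogen peroxide, OO
Why: 9-BBN hydroborates only the 1,1-disubstituted alkene (the trisubstituted one reacts far more slowly) and, in the rotamer with C14–H eclipsing the double bond, attacks the face flanked by the CH2 group C13 and not by the substituted C1 (allylic-strain-controlled hydroboration of a trans-2-substituted isopropenylcyclohexane), which gives the 15R alcohol after oxidation.

Step 13
Reactants: 17 primary alcohol
Product: 19 C2 aldehyde, via secondary ozonide 18 (not isolated)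
Conditions: O3, CH2Cl2, −78 °C; then Me2S, −78 °C → rt
Reagents that add atoms: ozone, [O-][O+]=O
Why: Ozonolysis (Criegee mechanism) cleaves the only remaining C=C bond and the reductive work-up frees the C2 aldehyde, which is in equilibrium with the six-membered lactol formed with the C16 hydroxyl.

Step 14
Reactants: 19 C2 aldehyde
Product: 21 α-hydroxy methyl ketone, via ethoxyvinyl carbinol 20 (not isolated)
Conditions: 1-ethoxyvinyllithium (from ethyl vinyl ether, t-BuLi, THF, −78 → 0 °C), THF, −78 °C; then 0.5 M HCl, THF, 0 °C
Reagents that add atoms: ethyl vinyl ether, C=COCC; water, O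
Why: Lithiated ethyl vinyl ether is an acetyl anion equivalent that adds to the aldehyde released from its lactol by the base, and dilute acid hydrolyses the enol ether much faster than the dimethyl acetal, giving the acyloin as a C2 epimer mixture that is corrected in step 15.

Step 15
Reactants: 21 α-hydroxy methyl ketone
Product: 22 bicyclic methyl acetal
Conditions: CSA (0.1 equiv), MeOH, 0 °C → rt; then DBU (0.5 equiv), rt
Reagents that add atoms: none
Why: Acid-catalysed transacetalisation closes the five-membered cyclic acetal between C9 and the C2 hydroxyl, the only hydroxyl that can reach C9 through a five- or six-membered ring, and DBU then epimerises the enolisable α-alkoxy ketone centre C2 to the thermodynamic exo-acetyl isomer, trans to the C1–C14 bond on the convex face of the cis-fused bicycle.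

Step 16
Reactants: 22 bicyclic methyl acetal
Product: 23 keto acid
Conditions: TEMPO (0.1 equiv), NaClO2, NaOCl (cat.), MeCN/phosphate buffer pH 6.7, 35 °C
Reagents that add atoms: sodium chlorite, [Na+].[O-]Cl=O
Why: TEMPO-catalysed oxidation with chlorite as terminal oxidant (Zhao variant of the Anelli oxidation) takes the primary alcohol to the acid at near-neutral pH, where the methyl acetal, the ketone and the α-stereocentre C15 are stable.

Step 17
Reactants: 23 keto acid
Product: 24 allyl ester
Conditions: allyl bromide, KHCO3, DMF, rt
Reagents that add atoms: allyl bromide, C=CCBr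
Why: SN2 O-alkylation of the potassium carboxylate gives an ester that survives Lewis acid, fluoride and SmI2 and can later be removed with palladium under neutral conditions.

Step 18
Reactants: 24 allyl ester; 5 (R)-bis-TBS allylsilane
Product: 25 C9-allylated 2,5-cis tetrahydrofuran
Conditions: BF3·OEt2, CH2Cl2, −78 → −30 °C
Reagents that add atoms: none
Why: In this Hosomi–Sakurai-type C-glycosylation BF3 ionises the methyl acetal to the bicyclic oxocarbenium ion, which the allylsilane attacks through its CH2 terminus (SE2′, creating the C7 exo-methylene) on the convex face, trans to the adjacent C10–C11 bond, so that C8 ends cis to the C2 acetyl group.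

Step 19
Reactants: 25 C9-allylated 2,5-cis tetrahydrofuran
Product: 26 C4 primary alcohol
Conditions: HF·pyridine, pyridine, THF, 0 °C
Reagents that add atoms: none
Why: Buffered HF·pyridine cleaves the unhindered primary TBS ether much faster than the secondary allylic one (chemoselective desilylation).

Step 20
Reactants: 26 C4 primary alcohol
Product: 27 keto aldehyde
Conditions: Dess–Martin periodinane, NaHCO3, CH2Cl2, 0 °C → rt
Reagents that add atoms: none
Why: Dess–Martin oxidation under bicarbonate buffering gives the β-silyloxy aldehyde without elimination and leaves the tertiary alcohol untouched.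

Step 21
Reactants: 27 keto aldehyde
Product: 28 tricyclic 3,4-diol
Conditions: SmI2 (0.1 M in THF, 4 equiv), THF, −78 → −20 °C, 27 added by syringe pump (final 2 mM); then aq. NaHCO3
Reagents that add atoms: none
Why: SmI2 transfers one electron to the aldehyde, the more easily reduced carbonyl, and the carbon of the Sm(III)-bound ketyl adds to the C3 ketone, which the same oxophilic Sm(III) activates, before a second electron gives the samarium diolate that is protonated on work-up. The closest known reaction type is the SmI2-mediated intramolecular ketone–aldehyde pinacol coupling, routine for five- and six-membered rings and known for medium rings. The oxonane closes in 9-exo-trig fashion (ketyl carbon onto the carbonyl carbon, carbonyl oxygen outside the ring), helped by the 2,5-cis tetrahydrofuran, which holds both chains on its convex face. C3 is set by chelation of Sm(III) between the ketone oxygen and the ring oxygen, which exposes the ketone face next to C2–H and anti to C1 to the C9-tethered ketyl and gives 3S, and C4 is set relative to C3 by the Sm(III) bridge between the two oxygens together with the extended C2–C3–C4–C5 segment of the forming ring, which gives the trans (3S,4R) diol. The step needs the aldehyde to be reduced before the α-alkoxy ketone (otherwise the C2–O bond is cleaved) and cyclisation to beat dimerisation, which low temperature, the absence of HMPA and slow addition at high dilution secure, while the allyl ester, the silyl ether, the free tertiary alcohol and the 1,1-disubstituted alkene are inert to SmI2 in THF.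

Step 22
Reactants: 28 tricyclic 3,4-diol
Product: 29 C4 octanoate
Conditions: octanoyl chloride, pyridine, DMAP (cat.), CH2Cl2, 0 °C
Reagents that add atoms: octanoyl chloride, CCCCCCCC(=O)Cl
Why: DMAP-catalysed acylation reacts only with the secondary C4 hydroxyl, since the other hydroxyls are tertiary or silylated.

Step 23
Reactants: 29 C4 octanoate
Product: 30 seco acid
Conditions: Pd(PPh3)4 (5 mol %), morpholine, THF, rt
Reagents that add atoms: none
Why: Pd(0) ionises the allyl ester to a π-allyl complex (Tsuji–Trost deallylation) that morpholine traps, freeing the acid without acid or base that could move the octanoate.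

Step 24
Reactants: 30 seco acid
Product: 32 silylated tetracyclic lactone, via mixed anhydride 31 (not isolated)
Conditions: 2,4,6-trichlorobenzoyl chloride, Et3N, THF, rt; then DMAP, toluene, 80 °C, 1 mM
Reagents that add atoms: none
Why: In this Yamaguchi lactonisation DMAP converts the mixed anhydride into an acylpyridinium ion that acylates the C3 hydroxyl, the only hydroxyl able to reach C16 through a seven-membered ring because the C11 hydroxyl lies trans across the cyclohexane.

Step 25
Reactants: 32 silylated tetracyclic lactone
Product: 33 target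
Conditions: HF·pyridine, pyridine, THF, 0 °C → rt
Reagents that add atoms: none
Why: Fluoride-driven cleavage of the remaining secondary silyl ether runs under mildly acidic conditions in which the lactone, the octanoate and the tertiary and allylic alcohols are stable.

**Compound list**

1 | (R)-α-hydroxy-γ-butyrolactone, (3R)-3-hydroxyoxolan-2-one | O=C1OCC[C@H]1O | starting material
2 | (3R)-3-(tert-butyldimethylsilyloxy)oxolan-2-one | O=C1OCC[C@H]1O[Si](C)(C)C(C)(C)C | intermediate
3 | (3R)-3-(tert-butyldimethylsilyloxy)-1-(trimethylsilyl)-2-[(trimethylsilyl)methyl]pentane-2,5-diol | C[Si](C)(C)CC(O)(C[Si](C)(C)C)[C@H](O[Si](C)(C)C(C)(C)C)CCO | intermediate (not isolated)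
4 | (3R)-3-(tert-butyldimethylsilyloxy)-4-[(trimethylsilyl)methyl]pent-4-en-1-ol | C=C(C[Si](C)(C)C)[C@H](O[Si](C)(C)C(C)(C)C)CCO | intermediate
5 | (R)-[3,5-bis(tert-butyldimethylsilyloxy)-2-methylenepentyl]trimethylsilane (C4–C8 allylsilane) | C=C(C[Si](C)(C)C)[C@H](O[Si](C)(C)C(C)(C)C)CCO[Si](C)(C)C(C)(C)C | intermediate
6 | (R)-(−)-carvone | CC1=CC[C@H](CC1=O)C(C)=C | starting material
7 | (1R,4R,6R)-1-methyl-4-(prop-1-en-2-yl)-7-oxabicyclo[4.1.0]heptan-2-one (oxirane trans to isopropenyl) | O=C1[C@]2(C)O[C@@H]2C[C@H](C1)C(C)=C | intermediate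
8 | (1R,4R)-1-methyl-4-(prop-1-en-2-yl)cyclohexane-1,2-diol, epimer mixture at C2, tertiary OH trans to isopropenyl | C[C@@]1(O)CC[C@H](CC1O)C(C)=C | intermediate
9 | (2R,5R)-2-hydroxy-2-methyl-5-(prop-1-en-2-yl)cyclohexan-1-one | C[C@@]1(O)CC[C@H](CC1=O)C(C)=C | intermediate
10 | (2R,5R)-2-methyl-5-(prop-1-en-2-yl)-2-(triethylsilyloxy)cyclohexan-1-one | C[C@@]1(O[Si](CC)(CC)CC)CC[C@H](CC1=O)C(C)=C | intermediate
11 | (3R,6R)-6-methyl-3-(prop-1-en-2-yl)-6-(triethylsilyloxy)cyclohex-1-en-1-yl trifluoromethanesulfonate | C[C@@]1(O[Si](CC)(CC)CC)CC[C@H](C=C1OS(=O)(=O)C(F)(F)F)C(C)=C | intermediate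
12 | (3R,6R)-6-methyl-3-(prop-1-en-2-yl)-6-(triethylsilyloxy)cyclohex-1-ene-1-carbaldehyde | C[C@@]1(O[Si](CC)(CC)CC)CC[C@H](C=C1C=O)C(C)=C | intermediate
13 | trimethylsilyl enol ether of 14 (C9=C10, silyloxy group syn to C1) | C[Si](C)(C)O/C=C1\[C@@H](C=C(C)C)[C@H](C(C)=C)CC[C@@]1(C)O[Si](CC)(CC)CC | intermediate (not isolated)
14 | cyclohexanecarbaldehyde with C10 formyl and C1 2-methylprop-1-enyl cis, C14 isopropenyl trans to the C1 group, C11 OTES cis to the formyl group | C[C@@]1(O[Si](CC)(CC)CC)CC[C@H]([C@H](C=C(C)C)[C@@H]1C=O)C(C)=C | intermediate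
15 | dimethyl acetal of 14 with free C11 hydroxyl | C[C@@]1(O)CC[C@H]([C@H](C=C(C)C)[C@@H]1C(OC)OC)C(C)=C | intermediate
16 | B-alkyl-9-borabicyclo[3.3.1]nonane from 15 (boron on C16, 15S) | C[C@@]1(O)CC[C@H]([C@H](C=C(C)C)[C@@H]1C(OC)OC)[C@@H](C)CB1C2CCCC1CCC2 | intermediate (not isolated)
17 | primary alcohol from 15 (15R, C16 OH) | C[C@@]1(O)CC[C@H]([C@H](C=C(C)C)[C@@H]1C(OC)OC)[C@@H](C)CO | intermediate
18 | secondary ozonide (1,2,4-trioxolane) of 17 | C[C@@]1(O)CC[C@H]([C@H](C2OOC(C)(C)O2)[C@@H]1C(OC)OC)[C@@H](C)CO | intermediate (not isolated)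
19 | C2 aldehyde (open form of the six-membered lactol with the C16 OH) | C[C@@]1(O)CC[C@H]([C@H](C=O)[C@@H]1C(OC)OC)[C@@H](C)CO | intermediate
20 | 1-ethoxyvinyl carbinol, C2 epimer mixture | C[C@@]1(O)CC[C@H]([C@H](C(O)C(=C)OCC)[C@@H]1C(OC)OC)[C@@H](C)CO | intermediate (not isolated)
21 | α-hydroxy methyl ketone, C2 epimer mixture | C[C@@]1(O)CC[C@H]([C@H](C(O)C(C)=O)[C@@H]1C(OC)OC)[C@@H](C)CO | intermediate
22 | cis-fused hexahydroisobenzofuran methyl acetal with exo C2 acetyl, C11 OH and C16 CH2OH | CO[C@@H]1O[C@H](C(C)=O)[C@H]2[C@@H](CC[C@@](C)(O)[C@H]21)[C@@H](C)CO | intermediate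
23 | keto acid from 22 (C16 CO2H) | CO[C@@H]1O[C@H](C(C)=O)[C@H]2[C@@H](CC[C@@](C)(O)[C@H]21)[C@@H](C)C(=O)O | intermediate
24 | allyl ester of 23 | CO[C@@H]1O[C@H](C(C)=O)[C@H]2[C@@H](CC[C@@](C)(O)[C@H]21)[C@@H](C)C(=O)OCC=C | intermediate
25 | 2,5-cis THF with C9–C8 bond, C7 exo-methylene, (6R)-OTBS and C4 OTBS | CC(C)(C)[Si](C)(C)OCC[C@@H](O[Si](C)(C)C(C)(C)C)C(=C)C[C@@H]1O[C@H](C(C)=O)[C@H]2[C@@H](CC[C@@](C)(O)[C@H]21)[C@@H](C)C(=O)OCC=C | intermediate
26 | C4 primary alcohol from 25 | OCC[C@@H](O[Si](C)(C)C(C)(C)C)C(=C)C[C@@H]1O[C@H](C(C)=O)[C@H]2[C@@H](CC[C@@](C)(O)[C@H]21)[C@@H](C)C(=O)OCC=C | intermediate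
27 | keto aldehyde (C3 methyl ketone, C4 aldehyde) | O=CC[C@@H](O[Si](C)(C)C(C)(C)C)C(=C)C[C@@H]1O[C@H](C(C)=O)[C@H]2[C@@H](CC[C@@](C)(O)[C@H]21)[C@@H](C)C(=O)OCC=C | intermediate
28 | tricyclic (3S,4R)-diol allyl ester with 6-OTBS | C=C1C[C@@H]2O[C@@H]([C@H]3[C@@H](CC[C@@](C)(O)[C@H]32)[C@@H](C)C(=O)OCC=C)[C@@](C)(O)[C@H](O)C[C@H]1O[Si](C)(C)C(C)(C)C | intermediate
29 | C4 octanoate of 28 | C=C1C[C@@H]2O[C@@H]([C@H]3[C@@H](CC[C@@](C)(O)[C@H]32)[C@@H](C)C(=O)OCC=C)[C@@](C)(O)[C@H](OC(=O)CCCCCCC)C[C@H]1O[Si](C)(C)C(C)(C)C | intermediate
30 | seco acid from 29 | C=C1C[C@@H]2O[C@@H]([C@H]3[C@@H](CC[C@@](C)(O)[C@H]32)[C@@H](C)C(=O)O)[C@@](C)(O)[C@H](OC(=O)CCCCCCC)C[C@H]1O[Si](C)(C)C(C)(C)C | intermediate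
31 | mixed anhydride of 30 with 2,4,6-trichlorobenzoic acid | C=C1C[C@@H]2O[C@@H]([C@H]3[C@@H](CC[C@@](C)(O)[C@H]32)[C@@H](C)C(=O)OC(=O)c2c(Cl)cc(Cl)cc2Cl)[C@@](C)(O)[C@H](OC(=O)CCCCCCC)C[C@H]1O[Si](C)(C)C(C)(C)C | intermediate (not isolated)
32 | 6-O-TBS tetracyclic lactone | C=C1C[C@@H]2O[C@H]3[C@H]4[C@@H](CC[C@@](C)(O)[C@H]42)[C@@H](C)C(=O)O[C@@]3(C)[C@H](OC(=O)CCCCCCC)C[C@H]1O[Si](C)(C)C(C)(C)C | intermediate
33 | target | C=C1C[C@@H]2O[C@H]3[C@H]4[C@@H](CC[C@@](C)(O)[C@H]42)[C@@H](C)C(=O)O[C@@]3(C)[C@H](OC(=O)CCCCCCC)C[C@H]1O | target

**Count and risks**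

Total: 25 steps. Longest linear sequence: 22 steps (steps 4–25, from (R)-carvone); the allylsilane 5 takes 3 steps (steps 1–3).

Steps most likely to fail:

1. Step 21. The nine-membered closure is slow. The ketyl may therefore be reduced on to the alcohol, the α-alkoxy ketone may take up an electron and lose its C2–O bond, or the ketone may be attacked on its other face. Fallback: starting again from 27, the two carbonyl groups are coupled on low-valent titanium (TiCl3(DME)1.5, Zn–Cu couple, DME, rt, syringe-pump addition, aqueous K2CO3 work-up before deoxygenation sets in). This is a McMurry-type pinacol coupling in which both carbonyls are bound and reduced on the titanium surface, so no free ketyl has to survive, and it is established for medium and large rings. It gives 28 directly, where the route is rejoined; no new compound is formed on the way (F0).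

2. Step 24. Acylation of the hindered tertiary C3 hydroxyl may be slower than oligomerisation or migration of the neighbouring octanoate. Fallback: the order is inverted and the ring is closed by alkoxide transesterification instead of carboxyl activation. Diol 28 is treated with NaH (1.1 equiv) in THF over 4 Å molecular sieves, 0 °C → rt, so that the C3 alkoxide displaces allyl alcohol from the ester and forms the seven-membered lactone, the 6-O-TBS 4-hydroxy lactone F1. Octanoyl chloride, pyridine and DMAP then acylate the secondary C4 hydroxyl of F1, and the route is rejoined at 32.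

3. Step 5. Trans-diaxial opening would deliver hydride to the tertiary oxirane carbon, or intramolecular delivery from the alkoxyaluminate could do the same, with loss of the C11 oxygen. Fallback: the regiochemistry is enforced by titanium chelation in two steps. Epoxide 7 is reduced with NaBH4/CeCl3·7H2O in MeOH at 0 °C to the epoxy alcohol F2. Ti(OiPr)4 and LiBH4 in benzene/THF then open the 2,3-epoxy alcohol at the carbon remote from the carbinol (C3-selective opening of titanium-bound epoxy alcohols), which gives diol 8, where the route is rejoined.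

Further compounds
F0 | step 21 | none | none
F1 | step 24 | 6-O-TBS 4-hydroxy lactone (seven-membered lactone closed, C4 OH free) | C=C1C[C@@H]2O[C@H]3[C@H]4[C@@H](CC[C@@](C)(O)[C@H]42)[C@@H](C)C(=O)O[C@@]3(C)[C@H](O)C[C@H]1O[Si](C)(C)C(C)(C)C
F2 | step 5 | (1S,4S,6R)-1-methyl-4-(prop-1-en-2-yl)-7-oxabicyclo[4.1.0]heptan-2-ol (epimer mixture at C2) | OC1[C@]2(C)O[C@@H]2C[C@H](C1)C(C)=C
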